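## The problem

Target 18 is a flavonol, a 2-aryl-3-hydroxychromen-4-one. Ring A (C4a, C5, C6, C7, C8, C8a) is a phloroglucinol nucleus, ring C carries O3, and ring B is a 4-methoxyphenyl group. There is no stereocenter, so nothing has to be set or relayed; the difficulty is regiochemical and chemoselective. C8 carries a 2-methylbut-3-en-2-yl group whose quaternary carbon sits between O7 and the ring oxygen O1. A prenyl electrophile would bond to the ring through its primary carbon, and the sigmatropic route through aryl prenyl ethers leaves the choice between C6 and C8 open. The two oxygens beside C8 must be told apart (one becomes O1, the other the free 7-hydroxyl), O5 must end free while O4' stays methylated, and O3 must be introduced at the right oxidation level. The tert-allyl group restricts the methods: strong acids can protonate the electron-rich ring at C8 and expel or shift the allyl cation, or add a neighbouring hydroxyl to the olefin; hydrogenolysis, halogens, peracids and dioxiranes attack the vinyl group; and the finished flavonol is oxidized by air in base. The enabling feature is that ring A carries oxygen on alternate carbons (C8a, C5, C7), the polyketide pattern. Cutting C7–C8 turns ring A into a triketide chain in which C8 is the α-carbon of a 3,3-dimethylpent-4-enoyl unit, so the quaternary carbon comes ready-made in ester 2 and O5 can be carried as the enol ether of a 2-pyrone.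

## Retrosynthesis

**End game (18 ⇒ 17 ⇒ 16).** The bonds cut are O7–allyl and O5–methyl. The methyl on O5 comes out of the key step and blocks O5 so that ring C can close only on O1. The cap on O7 must survive KOH and alkaline peroxide and leave without acid or hydrogen; an allyl ether does this, whereas a silyl ether para to a carbonyl is cleaved by hydroxide, a methoxymethyl ether needs acid and a benzyl ether needs hydrogenolysis. The O5 methyl is the only ether peri to the C4 carbonyl, so it is removed first by chelation (16 to 17) while O7 is still capped and no hydroxyl stands beside the olefin. The allyl group then leaves under neutral conditions with zerovalent palladium (17 to 18). The forward demand is chelation selectivity against the 4'-methoxy group.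

**Ring C (16 ⇒ 14 ⇒ 12 + 13).** Flavonol 16 is opened at O1–C2 and C3–O3 to chalcone 14, and 14 is cut at C2–C3 into acetophenone 12 and 4-methoxybenzaldehyde 13. The neighbouring cut, acyl transfer from an aroyl chloride to 12, reaches only a flavone after an acid-mediated dehydration, and the missing O3 would then have to be added by reagents that do not spare the vinyl group. The chalcone route runs in base throughout and takes O3 from hydrogen peroxide. The precursor 12 holds only ring A. The forward reaction must close on the β-carbon (six-membered ring) and not on the α-carbon (aurone); the electron-rich aryl group on the β-carbon speaks for this.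

**The acetyl group (12 ⇒ 11 ⇒ 10 ⇒ 9 ⇒ 7).** Ketone 12 goes back through carbinol 11 (C3–C4 bond, methyl Grignard addition) and allyl ether 10 to aldehyde 9, and 9 to the symmetric resorcinol 7 by cutting C4–C4a. A direct Friedel–Crafts acetylation of 7 would be two steps shorter, but it puts a strong Lewis acid on the most electron-rich and most acid-sensitive compound of the route. The magnesium-mediated formylation acts on the phenoxide in the presence of an amine. Formylation also breaks the symmetry: the two free ring carbons of 7 are equivalent, and once one bears the aldehyde the adjacent hydroxyl (future O1) is tied up in a hydrogen bond and the remote one (O7) is alkylated. The forward demands are monoformylation, selective O-alkylation, and oxidation of the ionizable carbinol 11 before it decomposes.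

**Ring A (7 ⇒ 5), the key cut.** Ring A of 7 is cut at C7–C8, which leads to its isomer, 2-pyrone 5, in which O on C8a is the ring oxygen and C7 the lactone carbonyl. Cutting the aryl–quaternary bond instead would require a tert-allyl electrophile or a sigmatropic shift with open regiochemistry. Cutting C4a–C5 or C5–C6 would not place the quaternary group between two equivalent oxygens. The precursor has no carbocycle and is assembled from two esters. The forward reaction asks that, after methoxide opens the lactone, the C8 enolate of the freed ketone acylates itself with the ester; aromatization makes this the only irreversible exit.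

**The pyrone (5 ⇒ 4 ⇒ 3 ⇒ 1 + 2).** The methyl ether of 5 is cut to hydroxypyrone 4, the lactone C–O bond (O on C8a to C7) to dioxo ester 3, and the C4a–C8a bond of 3 to the dianion of methyl acetoacetate 1 and methyl 3,3-dimethylpent-4-enoate 2. Ester 2 is a bulk intermediate and already contains the bond between C8 and the quaternary carbon. The forward acylation must beat proton transfer, and the methylation must go to O5 and not to the lactone oxygen.

## Roads not taken

**Alternative 1:** Ring C is cut at C4a–C4, C4–C3 and O1–C2 in one stroke. Iodophenol A2, carbon monoxide A4 and alkyne A3 would be joined by a palladium–phosphine catalyst in a secondary amine to give flavone A1.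
- Merits: three bonds and one ring in one step, full convergence, and closure regiochemistry fixed by the position of the iodine.
- Weak points: A1 is a flavone, so O3 still has to be added, and the mildest reagents for that (dioxiranes) would attack the vinyl group. A2 already contains ring A with its tert-allyl group, so the hardest bond of the target is left unsolved. The iodide is flanked on both sides in an electron-rich ring, which slows oxidative addition to zerovalent palladium. The two methoxymethyl ethers need acid at the end, when O7–H lies beside the olefin.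
- Comparison: for ring C alone this road is clearly shorter than steps 5 to 10 of the chosen plan. The chosen plan sets against it a defined origin of the C8 substituent, O3 delivered by peroxide during ring closure, and an end game free of acid.

**Alternative 2:** Ring A is cut into cyclobutenone A6 and siloxyalkyne A7. Heating would give a vinylketene that forms C8a–C8 and C6–C7 in a [2+2] step and C4a–C8a in a six-electron closure, leading to phenol A5.
- Merits: complete regiocontrol, neutral thermal conditions, and O1 free with O7 silylated from the outset. In this respect it is better than the chosen plan, whose diol 7 is symmetric and needs formylation and alkylation to tell the two hydroxyls apart.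
- Weak points: A7 must be made from ester 2 by ynolate homologation and O-silylation, and A6 is not a shelf reagent. The [2+2] step must bond the ketene carbon to the alkyne carbon that carries the quaternary centre. The silyl ether would not survive the hydroxide of the chalcone stage, and the ethyl ether at O5 is cleaved more slowly than a methyl ether.
- Comparison: the number of steps to the ring A stage is about the same. The chosen plan sets against the earlier differentiation its commodity materials, robust intermediates and a methyl ether at O5.

**Alternative 3:** Ring A is cut at C8–C8a and C4a–C5. Diene A9 and bromopyranone A10 would combine in a [4+2] sense, and elimination and desilylation would give A8, one deacetylation from 18.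
- Merits: rings B and C and O3 are in place first, O5 and O7 emerge free without protecting groups, and no question of O1 regiochemistry arises. On paper this is the shortest road, shorter than the chosen plan.
- Weak points: the C8–C8a bond must be made by the diene terminus that bears the quaternary substituent, attacking a 4-pyranone, which is a poor acceptor without an extra activating group. A9 has to be made by double silylation of a hindered β-keto ester with control of its terminal geometry. A10 needs a regioselective bromination.
- Comparison: the chosen plan is longer, but it buys the hindered bond in 2 and forms only an intramolecular C7–C8 bond in its key step.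

Key step: step 4

Assumption: the SMILES is read as the achiral 4H-chromen-4-one tautomer; the starting materials 1, 2 and 13 and all reagents, including MgI2·OEt2, are taken as commercial or prepared beforehand.

**Step 1**
Reactants: 1 methyl acetoacetate; 2 methyl 3,3-dimethylpent-4-enoate
Product: 3 methyl 7,7-dimethyl-3,5-dioxonon-8-enoate
Conditions: 1 (2.2 equiv), NaH, THF, 0 °C; n-BuLi, 0 °C; then 2, 0 °C → rt; aq HCl
Reagents that add atoms: none
Why: Claisen-type γ-acylation of the acetoacetate dianion: the terminal carbanion (future C4a) adds to the ester carbonyl of 2 (future C8a); the α-CH2 of 2 is neopentyl-like and weakly acidic, so addition should outrun proton transfer, and the excess dianion takes up the proton released by the more acidic product.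

**Step 2**
Reactants: 3 methyl 7,7-dimethyl-3,5-dioxonon-8-enoate
Product: 4 6-(2,2-dimethylbut-3-en-1-yl)-4-hydroxy-2H-pyran-2-one
Conditions: DBU, toluene, reflux; aq HCl
Reagents that add atoms: none
Why: Base-mediated lactonization: the enolate oxygen of the C8a ketone acylates the ester (6-exo-trig) with loss of methanol, the standard closure of 3,5-dioxo esters to 4-hydroxy-2-pyrones.

**Step 3**
Reactants: 4 6-(2,2-dimethylbut-3-en-1-yl)-4-hydroxy-2H-pyran-2-one
Product: 5 6-(2,2-dimethylbut-3-en-1-yl)-4-methoxy-2H-pyran-2-one
Conditions: Me2SO4, K2CO3, acetone, reflux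
Reagents that add atoms: dimethyl sulfate, COS(=O)(=O)OC
Why: O-Alkylation of a vinylogous acid; under these conditions 4-hydroxy-2-pyrones are methylated at the 4-oxygen (future O5) in preference to the lactone oxygen, as established for triacetic acid lactone.

**Step 4**
Reactants: 5 6-(2,2-dimethylbut-3-en-1-yl)-4-methoxy-2H-pyran-2-one
Product: 7 5-methoxy-2-(2-methylbut-3-en-2-yl)benzene-1,3-diol, via open-chain keto enoate 6 (not isolated)
Conditions: NaOMe (4 equiv), dry MeOH, reflux, Ar; then 1 M HCl to pH 6, 0 °C
Reagents that add atoms: none
Why: Methoxide adds to the lactone carbonyl (future C7) and the ring opens to keto enoate 6, in which C7 and C4a stay cis on the C5–C6 double bond as the ring held them; this E enol ether is also the more stable geometry. The freed C8a ketone enolizes reversibly toward C4a, which leads nowhere except back to 5, and toward C8; only the C8 enolate can reach the ester, and it forms C7–C8 in a 6-(enolendo)-exo-trig Claisen (Dieckmann-type) closure that builds ring A. Loss of methoxide gives a cyclohexenedione that tautomerizes to the resorcinol and is deprotonated, which makes the sequence irreversible and drains the equilibrium between 5 and 6. The closest known reaction type is the alkoxide-induced isomerization of 4-methoxy-6-methyl-2-pyrone to phloroglucinol monomethyl ether, and more broadly the Claisen cyclization of 3,5-dioxo esters to phloroglucinols; the difference here is only the quaternary neighbour of the nucleophilic carbon. Methoxide in methanol is used so that addition–elimination at C5 exchanges methoxy for methoxy, and water is excluded so that the ester is not saponified. No stereocenter is formed. The selectivity needed, C-acylation at C8 over all reversible alternatives, is secured by thermodynamics, since aromatization is the only exit from the equilibrating set of species.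

**Step 5**
Reactants: 7 5-methoxy-2-(2-methylbut-3-en-2-yl)benzene-1,3-diol
Product: 9 2,4-dihydroxy-6-methoxy-3-(2-methylbut-3-en-2-yl)benzaldehyde, via hydroxymethyl phenol 8 (not isolated)
Conditions: MgCl2, Et3N, (CH2O)n, MeCN, reflux; then cold dilute HCl
Reagents that add atoms: formaldehyde (as paraformaldehyde), C=O
Why: Casnati–Skattebøl ortho-formylation: the magnesium phenoxide delivers formaldehyde to the ortho carbon to give 8, whose magnesium alkoxide passes hydride to a second formaldehyde; the two free ring carbons of 7 are equivalent, the formyl group deactivates the ring toward a second entry, and no acid touches the tert-allyl arene during the reaction.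

**Step 6**
Reactants: 9 2,4-dihydroxy-6-methoxy-3-(2-methylbut-3-en-2-yl)benzaldehyde
Product: 10 2-hydroxy-6-methoxy-3-(2-methylbut-3-en-2-yl)-4-(prop-2-en-1-yloxy)benzaldehyde
Conditions: allyl bromide (1.1 equiv), K2CO3, acetone, reflux
Reagents that add atoms: allyl bromide, C=CCBr
Why: Williamson etherification: the hydroxyl next to the formyl group (future O1) is held in a hydrogen bond and flanked on both sides, so the more acidic hydroxyl para to the formyl group (O7) is alkylated, as is usual for 2,4-dihydroxybenzaldehydes.

**Step 7**
Reactants: 10 2-hydroxy-6-methoxy-3-(2-methylbut-3-en-2-yl)-4-(prop-2-en-1-yloxy)benzaldehyde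
Product: 11 2-(1-hydroxyethyl)-3-methoxy-6-(2-methylbut-3-en-2-yl)-5-(prop-2-en-1-yloxy)phenol (racemic)
Conditions: MeMgBr (2.5 equiv), THF, −20 → 0 °C; then aq NH4Cl; crude product used at once
Reagents that add atoms: methylmagnesium bromide, C[Mg]Br
Why: Grignard 1,2-addition: the first equivalent deprotonates the chelated phenol and the second adds to the aldehyde within the magnesium chelate; the carbinol center is formed racemic and is removed in step 8.

**Step 8**
Reactants: 11 2-(1-hydroxyethyl)-3-methoxy-6-(2-methylbut-3-en-2-yl)-5-(prop-2-en-1-yloxy)phenol
Product: 12 1-[2-hydroxy-6-methoxy-3-(2-methylbut-3-en-2-yl)-4-(prop-2-en-1-yloxy)phenyl]ethan-1-one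
Conditions: activated MnO2, CH2Cl2, rt
Reagents that add atoms: none
Why: Benzylic oxidation with MnO2, a neutral heterogeneous oxidant that takes benzylic alcohols to aryl ketones and leaves isolated olefins and aryl ethers alone; the product is stabilized by the hydrogen bond from O1–H.

**Step 9**
Reactants: 12 1-[2-hydroxy-6-methoxy-3-(2-methylbut-3-en-2-yl)-4-(prop-2-en-1-yloxy)phenyl]ethan-1-one; 13 4-methoxybenzaldehyde
Product: 14 (2E)-1-[2-hydroxy-6-methoxy-3-(2-methylbut-3-en-2-yl)-4-(prop-2-en-1-yloxy)phenyl]-3-(4-methoxyphenyl)prop-2-en-1-one
Conditions: KOH, EtOH–H2O, rt; then cold dilute HCl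
Reagents that add atoms: none
Why: Claisen–Schmidt condensation: the methyl ketone enolate adds to the non-enolizable aldehyde 13 and the aldol loses water by an E1cB path to the E-enone; 2'-hydroxy-4',6'-dialkoxyacetophenones are standard substrates.

**Step 10**
Reactants: 14 (2E)-1-[2-hydroxy-6-methoxy-3-(2-methylbut-3-en-2-yl)-4-(prop-2-en-1-yloxy)phenyl]-3-(4-methoxyphenyl)prop-2-en-1-one
Product: 16 3-hydroxy-5-methoxy-2-(4-methoxyphenyl)-8-(2-methylbut-3-en-2-yl)-7-(prop-2-en-1-yloxy)-4H-chromen-4-one, via trans-dihydroflavonol 15 (not isolated)
Conditions: H2O2 (30%), aq NaOH, MeOH, 0 °C → rt; then dilute HCl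
Reagents that add atoms: hydrogen peroxide, OO
Why: Algar–Flynn–Oyamada reaction: oxa-Michael closure of the phenoxide on the β-carbon (6-endo-trig) with oxygen transfer from hydroperoxide to the α-carbon gives the trans-dihydroflavonol 15, which alkaline peroxide dehydrogenates to the flavonol; the 4-methoxyphenyl group stabilizes positive character at the β-carbon and so favours the six-membered over the five-membered (aurone) closure, and unactivated olefins do not react with alkaline H2O2.

**Step 11**
Reactants: 16 3-hydroxy-5-methoxy-2-(4-methoxyphenyl)-8-(2-methylbut-3-en-2-yl)-7-(prop-2-en-1-yloxy)-4H-chromen-4-one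
Product: 17 3,5-dihydroxy-2-(4-methoxyphenyl)-8-(2-methylbut-3-en-2-yl)-7-(prop-2-en-1-yloxy)-4H-chromen-4-one
Conditions: MgI2·OEt2 (excess), THF, reflux; then aq NH4Cl
Reagents that add atoms: none
Why: Chelation-controlled ether cleavage: magnesium held between the C4 carbonyl and O5 activates only the peri methyl ether toward SN2 attack by iodide, as in the known MgI2 demethylation of 5-methoxyflavanones that carry acid-sensitive prenyl groups; O4' and O7 cannot chelate, and with O7 still capped no hydroxyl stands beside the olefin.

**Step 12**
Reactants: 17 3,5-dihydroxy-2-(4-methoxyphenyl)-8-(2-methylbut-3-en-2-yl)-7-(prop-2-en-1-yloxy)-4H-chromen-4-one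
Product: 18 3,5,7-trihydroxy-2-(4-methoxyphenyl)-8-(2-methylbut-3-en-2-yl)-4H-chromen-4-one
Conditions: Pd(PPh3)4 (5 mol %), morpholine, THF, rt, Ar
Reagents that add atoms: none
Why: Tsuji–Trost deallylation: zerovalent palladium ionizes the aryl allyl ether to an allylpalladium cation that morpholine captures; the tert-allyl group is bonded through carbon, has no leaving group and is inert, and the conditions are neutral.

## Compound list

1 | methyl acetoacetate (methyl 3-oxobutanoate) | CC(=O)CC(=O)OC | starting material
2 | methyl 3,3-dimethylpent-4-enoate | COC(=O)CC(C)(C)C=C | starting material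
3 | methyl 7,7-dimethyl-3,5-dioxonon-8-enoate | C=CC(C)(C)CC(=O)CC(=O)CC(=O)OC | intermediate
4 | 6-(2,2-dimethylbut-3-en-1-yl)-4-hydroxy-2H-pyran-2-one | C=CC(C)(C)Cc1cc(O)cc(=O)o1 | intermediate
5 | 6-(2,2-dimethylbut-3-en-1-yl)-4-methoxy-2H-pyran-2-one | C=CC(C)(C)Cc1cc(OC)cc(=O)o1 | intermediate
6 | methyl (2E)-3-methoxy-7,7-dimethyl-5-oxonona-2,8-dienoate (formed in the flask in step 4, not isolated) | C=CC(C)(C)CC(=O)C/C(OC)=C\C(=O)OC | intermediate
7 | 5-methoxy-2-(2-methylbut-3-en-2-yl)benzene-1,3-diol | C=CC(C)(C)c1c(O)cc(OC)cc1O | intermediate
8 | 4-(hydroxymethyl)-5-methoxy-2-(2-methylbut-3-en-2-yl)benzene-1,3-diol (formed in the flask in step 5 as its magnesium salt, not isolated) | C=CC(C)(C)c1c(O)cc(OC)c(CO)c1O | intermediate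
9 | 2,4-dihydroxy-6-methoxy-3-(2-methylbut-3-en-2-yl)benzaldehyde | C=CC(C)(C)c1c(O)cc(OC)c(C=O)c1O | intermediate
10 | 2-hydroxy-6-methoxy-3-(2-methylbut-3-en-2-yl)-4-(prop-2-en-1-yloxy)benzaldehyde | C=CCOc1cc(OC)c(C=O)c(O)c1C(C)(C)C=C | intermediate
11 | 2-(1-hydroxyethyl)-3-methoxy-6-(2-methylbut-3-en-2-yl)-5-(prop-2-en-1-yloxy)phenol, racemic | C=CCOc1cc(OC)c(C(C)O)c(O)c1C(C)(C)C=C | intermediate
12 | 1-[2-hydroxy-6-methoxy-3-(2-methylbut-3-en-2-yl)-4-(prop-2-en-1-yloxy)phenyl]ethan-1-one | C=CCOc1cc(OC)c(C(C)=O)c(O)c1C(C)(C)C=C | intermediate
13 | 4-methoxybenzaldehyde | COc1ccc(C=O)cc1 | starting material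
14 | (2E)-1-[2-hydroxy-6-methoxy-3-(2-methylbut-3-en-2-yl)-4-(prop-2-en-1-yloxy)phenyl]-3-(4-methoxyphenyl)prop-2-en-1-one | C=CCOc1cc(OC)c(C(=O)/C=C/c2ccc(OC)cc2)c(O)c1C(C)(C)C=C | intermediate
15 | trans-3-hydroxy-5-methoxy-2-(4-methoxyphenyl)-8-(2-methylbut-3-en-2-yl)-7-(prop-2-en-1-yloxy)-2,3-dihydro-4H-chromen-4-one, racemic, (2R,3R) enantiomer drawn (formed in the flask in step 10, not isolated) | C=CCOc1cc(OC)c2C(=O)[C@H](O)[C@@H](c3ccc(OC)cc3)Oc2c1C(C)(C)C=C | intermediate
16 | 3-hydroxy-5-methoxy-2-(4-methoxyphenyl)-8-(2-methylbut-3-en-2-yl)-7-(prop-2-en-1-yloxy)-4H-chromen-4-one | C=CCOc1cc(OC)c2c(=O)c(O)c(-c3ccc(OC)cc3)oc2c1C(C)(C)C=C | intermediate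
17 | 3,5-dihydroxy-2-(4-methoxyphenyl)-8-(2-methylbut-3-en-2-yl)-7-(prop-2-en-1-yloxy)-4H-chromen-4-one | C=CCOc1cc(O)c2c(=O)c(O)c(-c3ccc(OC)cc3)oc2c1C(C)(C)C=C | intermediate
18 | 3,5,7-trihydroxy-2-(4-methoxyphenyl)-8-(2-methylbut-3-en-2-yl)-4H-chromen-4-one | C=CC(C)(C)c1c(O)cc(O)c2c(=O)c(O)c(-c3ccc(OC)cc3)oc12 | target

## Step count and least certain steps

Total: 12 steps. Longest linear sequence: 12 steps (from 1 and 2 to 18); aldehyde 13 enters in step 9.

**Step 4 (key step).** The closure may fail to outrun the side reactions of the open chain. The C8 enolate is the minor enolate and its carbon is flanked by a quaternary centre, so C-acylation is slow. Meanwhile methoxide can add to the C8a ketone and split the chain by retro-Claisen cleavage, and traces of hydroxide can saponify the ester, after which decarboxylation ends the sequence. Fallback: separate opening and closure. Pyrone 5 would be opened with Mg(OMe)2 in MeOH at rt, which should stop at the magnesium-chelated open chain, and keto enoate 6 would be isolated. It would then be treated with LiN(i-Pr)2 (2.2 equiv) in THF at −78 → 0 °C, so that the C8 carbanion is formed in full as part of a dianion in a medium without nucleophilic alkoxide, and closes to 7 on warming. The detour sets out from 5 and returns at 7, and makes no compound outside the list (F0).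

**Step 10.** After epoxidation of the twisted enone, the phenoxide may close on the α-carbon (five-membered ring), which diverts material to the aurone series; the 6'-methoxy group is known to favour this. Fallback from 12: the lithium dianion of 12 (LiN(SiMe3)2, THF, −78 °C) would be C-acylated with 4-methoxybenzoyl chloride to give the β-diketone F1. Mild cyclodehydration (catalytic p-TsOH, toluene, 80 °C) would give the flavone F2. Deprotonation of F2 at C3 with LiN(i-Pr)2, trapping with B(OMe)3 and oxidation with H2O2/AcOH would give flavonol 16, where the route is rejoined.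

**Step 7 (with step 8).** The electron-rich o-hydroxybenzylic carbinol 11 may ionize to a quinone methide during work-up or on the oxidant surface and oligomerize. Fallback from 10: the chelated hydroxyl would be capped (NaH, MOMCl, DMF) to give the methoxymethyl ether aldehyde F3. MeMgBr would give the carbinol F4, which can no longer form a quinone methide, and Dess–Martin periodinane would give the ketone F5. Brief treatment with dilute HCl in MeOH at rt would release the ortho-carbonyl phenol and return the route at 12.

**Step 11.** Demethylation may stall because magnesium is held by the 3-oxido-4-oxo chelate, iodide may also cleave the allyl ether, or hydrogen iodide formed from the free 3-hydroxyl may add to the vinyl group. Fallback from 16: deallylation first (Pd(PPh3)4, morpholine) would give the 3,7-diol F6, and acetylation (Ac2O, pyridine) the 3,7-diacetate F7, in which no hydroxyl stands beside the olefin. BCl3 in CH2Cl2 at −78 → 0 °C would cleave the chelated 5-methyl ether to the 5-hydroxy diacetate F8, and degassed K2CO3/MeOH would remove the acetates to give 18.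

**Step 1.** Proton transfer from ester 2 to the dianion, or slow addition to its β-branched carbonyl, may leave the acylation incomplete. Fallback from 2: saponification (LiOH, THF–H2O) would give the acid F9 and oxalyl chloride the acid chloride F10. F10 would acylate the lithium dienolate of 2,2,6-trimethyl-4H-1,3-dioxin-4-one (LiN(SiMe3)2, THF, −78 °C) to give the acyl dioxinone F11. Heating F11 in toluene would release acetone and the acylketene, which closes on its enol oxygen to hydroxypyrone 4, where the route is rejoined; 3 is bypassed.

## Further compounds

F0 | step 4 | none | none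
F1 | step 10 | 1-[2-hydroxy-6-methoxy-3-(2-methylbut-3-en-2-yl)-4-(prop-2-en-1-yloxy)phenyl]-3-(4-methoxyphenyl)propane-1,3-dione | C=CCOc1cc(OC)c(C(=O)CC(=O)c2ccc(OC)cc2)c(O)c1C(C)(C)C=C
F2 | step 10 | 5-methoxy-2-(4-methoxyphenyl)-8-(2-methylbut-3-en-2-yl)-7-(prop-2-en-1-yloxy)-4H-chromen-4-one | C=CCOc1cc(OC)c2c(=O)cc(-c3ccc(OC)cc3)oc2c1C(C)(C)C=C
F3 | step 7 | 6-methoxy-2-(methoxymethoxy)-3-(2-methylbut-3-en-2-yl)-4-(prop-2-en-1-yloxy)benzaldehyde | C=CCOc1cc(OC)c(C=O)c(OCOC)c1C(C)(C)C=C
F4 | step 7 | 1-[6-methoxy-2-(methoxymethoxy)-3-(2-methylbut-3-en-2-yl)-4-(prop-2-en-1-yloxy)phenyl]ethan-1-ol, racemic | C=CCOc1cc(OC)c(C(C)O)c(OCOC)c1C(C)(C)C=C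
F5 | step 7 | 1-[6-methoxy-2-(methoxymethoxy)-3-(2-methylbut-3-en-2-yl)-4-(prop-2-en-1-yloxy)phenyl]ethan-1-one | C=CCOc1cc(OC)c(C(C)=O)c(OCOC)c1C(C)(C)C=C
F6 | step 11 | 3,7-dihydroxy-5-methoxy-2-(4-methoxyphenyl)-8-(2-methylbut-3-en-2-yl)-4H-chromen-4-one | C=CC(C)(C)c1c(O)cc(OC)c2c(=O)c(O)c(-c3ccc(OC)cc3)oc12
F7 | step 11 | 5-methoxy-2-(4-methoxyphenyl)-8-(2-methylbut-3-en-2-yl)-4-oxo-4H-chromene-3,7-diyl diacetate | C=CC(C)(C)c1c(OC(C)=O)cc(OC)c2c(=O)c(OC(C)=O)c(-c3ccc(OC)cc3)oc12
F8 | step 11 | 5-hydroxy-2-(4-methoxyphenyl)-8-(2-methylbut-3-en-2-yl)-4-oxo-4H-chromene-3,7-diyl diacetate | C=CC(C)(C)c1c(OC(C)=O)cc(O)c2c(=O)c(OC(C)=O)c(-c3ccc(OC)cc3)oc12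
F9 | step 1 | 3,3-dimethylpent-4-enoic acid | C=CC(C)(C)CC(=O)O
F10 | step 1 | 3,3-dimethylpent-4-enoyl chloride | C=CC(C)(C)CC(=O)Cl
F11 | step 1 | 6-(4,4-dimethyl-2-oxohex-5-en-1-yl)-2,2-dimethyl-4H-1,3-dioxin-4-one | C=CC(C)(C)CC(=O)CC1=CC(=O)OC(C)(C)O1
A1 | alternative 1 | 5,7-bis(methoxymethoxy)-2-(4-methoxyphenyl)-8-(2-methylbut-3-en-2-yl)-4H-chromen-4-one | C=CC(C)(C)c1c(OCOC)cc(OCOC)c2c(=O)cc(-c3ccc(OC)cc3)oc12
A2 | alternative 1 | 2-iodo-3,5-bis(methoxymethoxy)-6-(2-methylbut-3-en-2-yl)phenol | C=CC(C)(C)c1c(O)c(I)c(OCOC)cc1OCOC
A3 | alternative 1 | 1-ethynyl-4-methoxybenzene | C#Cc1ccc(OC)cc1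
A4 | alternative 1 | carbon monoxide | [C-]#[O+]
A5 | alternative 2 | 5-ethoxy-2-(2-methylbut-3-en-2-yl)-3-[tri(propan-2-yl)silyloxy]phenol | C=CC(C)(C)c1c(O)cc(OCC)cc1O[Si](C(C)C)(C(C)C)C(C)C
A6 | alternative 2 | 3-ethoxycyclobut-2-en-1-one | CCOC1=CC(=O)C1
A7 | alternative 2 | [(3,3-dimethylpent-4-en-1-yn-1-yl)oxy]tri(propan-2-yl)silane | C=CC(C)(C)C#CO[Si](C(C)C)(C(C)C)C(C)C
A8 | alternative 3 | 5,7-dihydroxy-2-(4-methoxyphenyl)-8-(2-methylbut-3-en-2-yl)-4-oxo-4H-chromen-3-yl acetate | CC(=O)Oc1c(-c2ccc(OC)cc2)oc2c(C(C)(C)C=C)c(O)cc(O)c2c1=O
A9 | alternative 3 | 1-methoxy-5,5-dimethyl-1,3-bis(trimethylsilyloxy)hepta-1,3,6-triene (olefin geometry not fixed) | C=CC(C)(C)C=C(O[Si](C)(C)C)C=C(OC)O[Si](C)(C)C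
A10 | alternative 3 | 5-bromo-2-(4-methoxyphenyl)-4-oxo-4H-pyran-3-yl acetate | CC(=O)Oc1c(-c2ccc(OC)cc2)occ(Br)c1=O
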